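**Compound numbering used throughout**
1 tetradecane-1,14-diol · 2 its mono-acetate · 3 the acetoxy aldehyde · 4 vinylmagnesium bromide · 5 racemic allylic alcohol · 6 (R)-allylic alcohol · 7 prop-2-yn-1-ol · 8 its trichloroacetimidate · 9 (R)-allyl propargyl ether · 10 epoxy propargyl ether · 11 titanium alkoxide of 12 · 12 hydroxymethyl methylidene-oxolane · 13 its TBS ether · 14 silyloxymethyl α-methylidene lactone · 15 hydroxymethyl lactone · 16 lactone aldehyde · 17 target.

Assumption: ring atoms carry the lactone numbering of the target (O1, C2 carbonyl carbon, C3 methylidene-bearing carbon, C4 carboxyl-bearing carbon, C5 chain-bearing carbon), also in open-chain precursors; compound 10 is made and used as the mixture of its two epoxide epimers.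

## Analysis of the target

Compound 17 is a γ-butyrolactone (oxolan-2-one ring O1–C2–C3–C4–C5) with an exocyclic methylidene on C3, a free carboxylic acid on C4 and an unbranched 13-acetoxytridecyl chain on C5. It has two adjacent stereocentres, C5 (R) and C4 (S), and the chain and the carboxyl group lie on opposite faces of the ring (4,5-trans). The α-methylidene lactone is a Michael acceptor. The C4–H is α to the acid and γ to the lactone carbonyl, so base can epimerise C4 or move the C3=CH2 double bond into the ring. The primary acetate rules out alkoxide, hydroxide and hydride reagents once it is in place. The difficulty is therefore to set the trans C4/C5 pair and then reveal the acid and the lactone carbonyl without touching C4–H, the methylidene or the acetate. The strategy rests on the C3–C4 bond, which joins the methylidene carbon to the carboxyl-bearing stereocentre inside the ring. If C2 is taken at the ether level, O1–C2–C3 is a propargyl ether on the C5 oxygen, and a radical at C4 closing onto that alkyne makes the ring, the methylidene and the C4 stereocentre at once. The C4 radical can come from a terminal epoxide whose outer carbon is the future carboxyl carbon, so only C5 has to be enantiopure beforehand.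

## Retrosynthetic reasoning

**17 to 14.** The carboxyl group on C4 is taken back to a silyl-protected hydroxymethyl group; no skeletal bond is cut. The acid is placed last because it makes C4–H most acidic, and an acidic chromium oxidation can remove the silyl group and form the acid in one flask without base.

**14 to 13 to 12.** The lactone carbonyl is taken back to a ring CH2. In 13 this C2 is both allylic to the C3 methylidene and α to O1, so it is the most activated C–H site for a chromium-based allylic oxidation. The silyl ether of 13 keeps the C4 substituent at the alcohol level during that oxidation, so no base-sensitive β,γ-unsaturated aldehyde meets pyridine. What is gained is that the ring can be closed at the ether oxidation level.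

**12 to 10 (key disconnection).** The C3–C4 bond is cut. Cutting here leaves C4 as the inner carbon of a terminal epoxide and C3 as the inner carbon of an alkyne held on the C5 oxygen, both easy to make. The forward reaction is a single-electron epoxide opening by a titanocene reductant to a C4 radical, followed by 5-exo-dig closure. The configuration of the epoxide carbon in 10 does not matter, because the radical is planar.

**10 to 9.** The epoxide is taken back to the terminal alkene. The forward peracid oxidation must prefer the alkene over the terminal alkyne and needs no facial control.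

**9 to 6 and 8.** The propargylic O1–C2 bond is cut, not the C5–O bond, so the stereocentre is never a site of substitution. Because of the acetate the etherification must avoid an alkoxide, hence acid-catalysed transfer from the imidate 8, which is made from 7.

**6 to 5 to 3 and 4.** The bond between C5 and the vinyl carbon is cut. The two carbons of 4 become C4 and the carboxyl carbon. Addition is done racemically and 5 is resolved, because kinetic resolution of 1-alken-3-ols reaches high enantiopurity dependably; the cost is half the material at a cheap stage.

**3 to 2 to 1.** Oxidation and desymmetrising mono-acetylation. The symmetric C14 diol supplies C5, the whole chain and both chain oxygens, and the acetate is installed at the outset and carried through.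

## Alternatives that were turned down

**Alternative 1:** conjugate addition and Mannich trapping on a butenolide.
- Disconnection: on the butenolide A1, the C4–carboxyl-carbon bond and the C3–CH2 bond.
- Key step: LiC(SMe)3 adds to C4 anti to the C5 chain and the lactone enolate is trapped at C3 by the iminium salt CH2=NMe2+ I−, giving A2; no ring is formed.
- For: two C–C bonds in one flask. Anti addition to a 5-substituted butenolide is a very dependable source of the 4,5-trans relation, probably stronger than a radical ring closure on this point. The carboxyl carbon arrives at the acid oxidation level, so no late chromium oxidation.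
- Against: A1 needs its own asymmetric synthesis. After the key step the amine must be quaternised and eliminated, the orthothioester unmasked with thiophilic metal salts and the resulting thioester cleaved, and the silyl ether exchanged for the acetate. Thioester cleavage needs hydroxide or peroxide, which the acetate, the lactone and the methylidene acceptor do not tolerate, and liberated methanethiol adds to the methylidene lactone.
- Comparison: the chosen route builds ring, methylidene and C4 in one step and finishes with oxidation-level changes only; it gives up the firmer diastereocontrol of A2.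

**Alternative 2:** cyclopropane retro-aldol lactonisation.
- Disconnection: the lactone O1–C2 bond; the ring carbons and the C4 formyl group come from a cyclopropanated furan ester, and C5 carries only an allyl group.
- Key step: Ba(OH)2 in methanol removes an oxalate, the donor–acceptor cyclopropane opens by retro-aldol cleavage, and the freed C5 hydroxyl lactonises to A3.
- For: both stereocentres derive from one catalytic asymmetric cyclopropanation and a substrate-controlled allylation, with no resolution loss, so it is stronger on enantiocontrol and material throughput. The trans relation is thermodynamically backed because C4 is α to the formyl group.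
- Against: A3 lacks the C3 methylidene, ten chain carbons and the acetate. It would need cross-metathesis with an ω-acetoxy alkene (second-generation Grubbs catalyst), hydrogenation, aldehyde oxidation, and then α-methylenation of the free paraconic acid, which is a harsh finish. That is about four steps to A3 and about five after it.
- Comparison: the chosen route carries the full chain from step 1 and installs the methylidene in the ring-forming step.

**Alternative 3:** palladium cyclocarbonylation.
- Disconnection: O1–C2 and C2–C3; C2 is carbon monoxide inserted between the hydroxyl oxygen and the inner alkyne carbon of the anti homopropargylic alcohol A4.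
- Key step: A4, CO and PdCl2/PPh3/SnCl2 give A5, which is the same compound as 14.
- For: the lactone carbonyl arrives at the right oxidation level, so the allylic oxidation is avoided. C4 and C5 are both fixed in acyclic A4 before ring closure, so no cyclisation diastereoselectivity is at stake. On both points it is stronger than the chosen route.
- Against: A4 requires anti-selective addition of an enantiopure allenylmetal reagent bearing the silyloxymethyl group to aldehyde 3, and that reagent needs several steps and its own asymmetric step. The carbonylation needs pressurised CO and regioselective hydropalladation of a terminal alkyne. The overall length is about the same.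
- Comparison: the chosen route needs only one stereocentre from a classical resolution, uses vinyl and propargyl building blocks, avoids CO and tolerates both epoxide epimers; it pays with two chromium steps and less certain trans control.

Key step: step 8

## Route

Step 1
Reactants: 1 tetradecane-1,14-diol
Product: 2 14-hydroxytetradecyl acetate
Conditions: Ac2O (0.5 equiv), Et3N, DMAP (cat.), THF, 40 °C to rt; excess 1 recovered
Reagents that add atoms: acetic anhydride, CC(=O)OC(C)=O
Why: Statistical mono-acylation of a symmetric diol (DMAP-catalysed acyl transfer); using the diol in excess should bias the mixture towards the mono-ester, and unreacted 1 is recycled.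

Step 2
Reactants: 2 14-hydroxytetradecyl acetate
Product: 3 14-oxotetradecyl acetate
Conditions: TEMPO (cat.), PhI(OAc)2, CH2Cl2, rt
Reagents that add atoms: none
Why: TEMPO-catalysed oxidation of a primary alcohol stops at the aldehyde; the acetate and the saturated chain are inert.

Step 3
Reactants: 3 14-oxotetradecyl acetate; 4 vinylmagnesium bromide
Product: 5 rac-14-hydroxyhexadec-15-en-1-yl acetate
Conditions: CH2=CHMgBr (1.05 equiv), THF, −78 °C; aq NH4Cl at −78 °C
Reagents that add atoms: none
Why: Grignard 1,2-addition; at −78 °C with about one equivalent the aldehyde should react far faster than the remote acetate, and a cold quench prevents acyl transfer to the new alkoxide. The carbinol centre is formed racemic and resolved in step 4.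

Step 4
Reactants: 5 rac-14-hydroxyhexadec-15-en-1-yl acetate
Product: 6 (14R)-14-hydroxyhexadec-15-en-1-yl acetate
Conditions: Ti(OiPr)4, L-(+)-DIPT, t-BuOOH (0.6 equiv), 4 Å MS, CH2Cl2, −20 °C, run slightly beyond half conversion
Reagents that add atoms: none
Why: Sharpless kinetic resolution: with L-(+)-tartrate the (S)-enantiomer of a 1-alken-3-ol is epoxidised much faster, so the (R)-alcohol should remain in high enantiomeric purity and is separated from the polar epoxy alcohol by chromatography. This fixes C5.

Step 5
Reactants: 7 prop-2-yn-1-ol
Product: 8 prop-2-yn-1-yl 2,2,2-trichloroacetimidate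
Conditions: Cl3CCN, DBU (cat.), CH2Cl2, 0 °C
Reagents that add atoms: trichloroacetonitrile, ClC(Cl)(Cl)C#N
Why: Base-catalysed addition of an alcohol to trichloroacetonitrile (imidate formation), a standard activation of primary alcohols.

Step 6
Reactants: 6 (14R)-14-hydroxyhexadec-15-en-1-yl acetate; 8 prop-2-yn-1-yl 2,2,2-trichloroacetimidate
Product: 9 (14R)-14-(prop-2-yn-1-yloxy)hexadec-15-en-1-yl acetate
Conditions: 8 (2 equiv), TfOH (cat.), CH2Cl2/cyclohexane, 0 °C to rt
Reagents that add atoms: none
Why: Acid-catalysed O-alkylation with a trichloroacetimidate: protonated 8 passes its propargyl group to the hydroxyl oxygen of 6 and leaves as the neutral amide. No alkoxide is formed, so the acetate survives, and the C5–O bond is not broken, so the (R) configuration is retained.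

Step 7
Reactants: 9 (14R)-14-(prop-2-yn-1-yloxy)hexadec-15-en-1-yl acetate
Product: 10 (14R)-14-(oxiran-2-yl)-14-(prop-2-yn-1-yloxy)tetradecyl acetate (both epoxide epimers)
Conditions: mCPBA (1.5 equiv), CH2Cl2, 0 °C to rt
Reagents that add atoms: mCPBA, O=C(OO)c1cccc(Cl)c1
Why: Prilezhaev epoxidation; a peracid attacks the alkene much faster than the terminal alkyne. Facial selectivity is not needed because both epimers converge in step 8.

Step 8
Reactants: 10 (14R)-14-(oxiran-2-yl)-14-(prop-2-yn-1-yloxy)tetradecyl acetate
Product: 12 13-[(2R,3R)-3-(hydroxymethyl)-4-methylideneoxolan-2-yl]tridecyl acetate, via the Cp2Ti(Cl) alkoxide of the cyclised alcohol 11 (not isolated)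
Conditions: Cp2TiCl2 (2.5 equiv), Zn dust, THF, rt; the green Cp2TiCl solution added dropwise to 10 in THF; then 1 M HCl
Reagents that add atoms: none
Why: Cp2TiCl (trivalent titanium, made from Cp2TiCl2 and Zn) binds the epoxide oxygen and transfers one electron; the C–O bond to the more substituted carbon breaks, which puts titanium on the primary oxygen and leaves a secondary radical at C4 (titanocene-mediated reductive epoxide opening). The radical adds to the near carbon of the alkyne tethered through O1 in a 5-exo-dig closure that forms C3–C4 and the oxolane ring; the vinyl radical then takes a hydrogen atom from THF (or is reduced by a second Cp2TiCl and protonated on work-up) to give the methylidene, and HCl cleaves the Ti–O bond of 11. The closest known reaction type is this same titanocene-mediated cyclisation of epoxy propargyl ethers to 3-(hydroxymethyl)-4-methylideneoxolanes. The new stereocentre C4 is controlled by C5: in the chair-like 5-exo transition state the chain on C5 lies pseudo-equatorial and the CH2OTi group on the planar radical carbon turns to the opposite face, which should favour the 4,5-trans ring. Because the radical carbon is planar, both epoxide epimers of 10 pass through the same intermediate, so the step is stereoconvergent. The step needs cyclisation to outrun capture of the C4 radical by a second Cp2TiCl, which would expel the β-propargyloxy group; the oxygen in the tether speeds the closure and slow addition keeps the concentration of trivalent titanium low. Any minor cis isomer should be removable by chromatography here or as 13.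

Step 9
Reactants: 12 13-[(2R,3R)-3-(hydroxymethyl)-4-methylideneoxolan-2-yl]tridecyl acetate
Product: 13 13-[(2R,3R)-3-({[tert-butyl(dimethyl)silyl]oxy}methyl)-4-methylideneoxolan-2-yl]tridecyl acetate
Conditions: TBSCl, imidazole, DMF, rt
Reagents that add atoms: tert-butyldimethylsilyl chloride, CC(C)(C)[Si](C)(C)Cl
Why: Standard silylation of a primary alcohol; the silyl ether holds the C4 substituent at the alcohol level during step 10, so no base-sensitive β,γ-unsaturated aldehyde is exposed to pyridine.

Step 10
Reactants: 13 13-[(2R,3R)-3-({[tert-butyl(dimethyl)silyl]oxy}methyl)-4-methylideneoxolan-2-yl]tridecyl acetate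
Product: 14 13-[(2R,3R)-3-({[tert-butyl(dimethyl)silyl]oxy}methyl)-4-methylidene-5-oxooxolan-2-yl]tridecyl acetate
Conditions: CrO3 (excess), pyridine, CH2Cl2, rt (CrO3·2C5H5N formed in situ)
Reagents that add atoms: chromium trioxide, O=[Cr](=O)=O
Why: Allylic oxidation with CrO3·2C5H5N: the ring CH2 at C2 is both allylic and α to O1 and is the most activated C–H position, so it should be converted into the lactone carbonyl, a known conversion of 3-methylideneoxolanes into α-methylidene-γ-butyrolactones. Silyl ether, acetate, C4 and C5 are not touched.

Step 11
Reactants: 14 13-[(2R,3R)-3-({[tert-butyl(dimethyl)silyl]oxy}methyl)-4-methylidene-5-oxooxolan-2-yl]tridecyl acetate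
Product: 17 (2R,3S)-2-[13-(acetyloxy)tridecyl]-4-methylidene-5-oxooxolane-3-carboxylic acid, via the hydroxymethyl lactone 15 (not isolated), via the lactone aldehyde 16 (not isolated)
Conditions: CrO3, H2SO4, H2O (Jones oxidation), acetone, 0 °C to rt
Reagents that add atoms: water, O
Why: Jones oxidation with in-situ desilylation: aqueous H2SO4 in acetone cleaves the primary silyl ether and hexavalent chromium oxidises alcohol 15 through the hydrate of aldehyde 16 to the acid. The acidic medium avoids base-induced migration of the methylidene and epimerisation at C4; acetate and lactone are stable.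

## Compound list

1 | tetradecane-1,14-diol | OCCCCCCCCCCCCCCO | starting material
2 | 14-hydroxytetradecyl acetate | OCCCCCCCCCCCCCCOC(C)=O | intermediate
3 | 14-oxotetradecyl acetate | O=CCCCCCCCCCCCCCOC(C)=O | intermediate
4 | vinylmagnesium bromide | C=C[Mg]Br | starting material
5 | rac-14-hydroxyhexadec-15-en-1-yl acetate | C=CC(O)CCCCCCCCCCCCCOC(C)=O | intermediate
6 | (14R)-14-hydroxyhexadec-15-en-1-yl acetate | C=C[C@H](O)CCCCCCCCCCCCCOC(C)=O | intermediate
7 | prop-2-yn-1-ol | C#CCO | starting material
8 | prop-2-yn-1-yl 2,2,2-trichloroacetimidate | C#CCOC(=N)C(Cl)(Cl)Cl | intermediate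
9 | (14R)-14-(prop-2-yn-1-yloxy)hexadec-15-en-1-yl acetate | C#CCO[C@H](CCCCCCCCCCCCCOC(C)=O)C=C | intermediate
10 | (14R)-14-(oxiran-2-yl)-14-(prop-2-yn-1-yloxy)tetradecyl acetate, both epoxide epimers | C#CCO[C@H](CCCCCCCCCCCCCOC(C)=O)C1CO1 | intermediate
11 | Cp2Ti(Cl) alkoxide of 12 (tetravalent titanium; cyclopentadienyl rings written σ-bonded) | C=C1CO[C@H](CCCCCCCCCCCCCOC(C)=O)[C@H]1CO[Ti](Cl)(C1C=CC=C1)C1C=CC=C1 | intermediate (not isolated)
12 | 13-[(2R,3R)-3-(hydroxymethyl)-4-methylideneoxolan-2-yl]tridecyl acetate | C=C1CO[C@H](CCCCCCCCCCCCCOC(C)=O)[C@H]1CO | intermediate
13 | 13-[(2R,3R)-3-({[tert-butyl(dimethyl)silyl]oxy}methyl)-4-methylideneoxolan-2-yl]tridecyl acetate | C=C1CO[C@H](CCCCCCCCCCCCCOC(C)=O)[C@H]1CO[Si](C)(C)C(C)(C)C | intermediate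
14 | 13-[(2R,3R)-3-({[tert-butyl(dimethyl)silyl]oxy}methyl)-4-methylidene-5-oxooxolan-2-yl]tridecyl acetate | C=C1C(=O)O[C@H](CCCCCCCCCCCCCOC(C)=O)[C@H]1CO[Si](C)(C)C(C)(C)C | intermediate
15 | 13-[(2R,3R)-3-(hydroxymethyl)-4-methylidene-5-oxooxolan-2-yl]tridecyl acetate | C=C1C(=O)O[C@H](CCCCCCCCCCCCCOC(C)=O)[C@H]1CO | intermediate (not isolated)
16 | 13-[(2R,3S)-3-formyl-4-methylidene-5-oxooxolan-2-yl]tridecyl acetate | C=C1C(=O)O[C@H](CCCCCCCCCCCCCOC(C)=O)[C@H]1C=O | intermediate (not isolated)
17 | (2R,3S)-2-[13-(acetyloxy)tridecyl]-4-methylidene-5-oxooxolane-3-carboxylic acid | C=C1C(=O)O[C@H](CCCCCCCCCCCCCOC(C)=O)[C@H]1C(=O)O | target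

## Step count and least certain steps

Total: 11 steps. Longest linear sequence: 10 steps (steps 1–4 and 6–11); step 5 is a one-step branch.

**Step 8 (key step).** The C4 radical may be captured by a second equivalent of trivalent titanium before it cyclises, followed by loss of the β-propargyloxy group; the trans preference of the ring closure may also be incomplete. Fallback, setting out from 10: the epoxide would be hydrolysed (HClO4 cat., THF–H2O) to (14R)-15,16-dihydroxy-14-(prop-2-yn-1-yloxy)hexadecyl acetate F1. The primary hydroxyl would be silylated (TBSCl, imidazole, 0 °C) to (14R)-16-{[tert-butyl(dimethyl)silyl]oxy}-15-hydroxy-14-(prop-2-yn-1-yloxy)hexadecyl acetate F2. The secondary hydroxyl would be converted with 1,1'-thiocarbonyldiimidazole into (14R)-16-{[tert-butyl(dimethyl)silyl]oxy}-15-[(1H-imidazol-1-ylcarbonothioyl)oxy]-14-(prop-2-yn-1-yloxy)hexadecyl acetate F3. Bu3SnH/AIBN (slow addition, toluene, 90 °C) would then generate the same C4 radical by Barton–McCombie C–O homolysis, with no low-valent metal present to reduce it; 5-exo-dig closure and hydrogen transfer from the tin hydride return to the route at 13.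

**Step 6.** Propargyl transfer from the unactivated imidate may be slow, with acid-catalysed rearrangement of the imidate competing, and prolonged acid could ionise the allylic alcohol and erode its enantiopurity. Fallback, setting out from 6: the acetate would be removed (K2CO3, MeOH) to (14R)-hexadec-15-ene-1,14-diol F4 and the primary hydroxyl silylated selectively (TBSCl, imidazole, −20 °C) to (3R)-16-{[tert-butyl(dimethyl)silyl]oxy}hexadec-1-en-3-ol F5. Williamson etherification (NaH, propargyl bromide, Bu4NI, THF) would give tert-butyl(dimethyl){[(14R)-14-(prop-2-yn-1-yloxy)hexadec-15-en-1-yl]oxy}silane F6, desilylation (TBAF) would give (14R)-14-(prop-2-yn-1-yloxy)hexadec-15-en-1-ol F7, and acetylation (Ac2O, pyridine) returns to the route at 9.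

**Step 10.** Conversion may stall, or hydrogen abstraction at the tertiary allylic C4–H may compete and lead to transposition of the double bond. Fallback, setting out from 13: allylic hydroxylation at C2 (SeO2 cat., t-BuOOH, CH2Cl2) would give the lactol 13-[(2R,3R)-3-({[tert-butyl(dimethyl)silyl]oxy}methyl)-5-hydroxy-4-methylideneoxolan-2-yl]tridecyl acetate F8, and oxidation of this allylic lactol with MnO2 returns to the route at 14.

**Step 11.** Desilylation may be slow under the Jones conditions, and during a long exposure the double bond of 16 could migrate into the ring or the hydroxyl of 15 could translactonise. Fallback, setting out from 14: the silyl ether would be cleaved separately with HF·pyridine and 15 isolated, then oxidised under near-neutral conditions (TEMPO cat., PhI(OAc)2, MeCN–H2O) through 16 to the acid, rejoining the route at 17; no new compound is needed.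

**Step 4.** Epoxidation of the monosubstituted alkene is slow, so discrimination between the enantiomers at a practical conversion may be insufficient, and half of the material is lost by design. Fallback, setting out from 3: catalytic enantioselective vinyl transfer with Zn(CH=CH2)2 (from 4 and ZnCl2) and a chiral β-amino alcohol ligand chosen for Si-face delivery would give 6 directly, rejoining the route at 6 and skipping 5; no new compound is needed.

## Further compounds

F1 | step 8 | (14R)-15,16-dihydroxy-14-(prop-2-yn-1-yloxy)hexadecyl acetate, C15 epimers | C#CCO[C@H](CCCCCCCCCCCCCOC(C)=O)C(O)CO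
F2 | step 8 | (14R)-16-{[tert-butyl(dimethyl)silyl]oxy}-15-hydroxy-14-(prop-2-yn-1-yloxy)hexadecyl acetate | C#CCO[C@H](CCCCCCCCCCCCCOC(C)=O)C(O)CO[Si](C)(C)C(C)(C)C
F3 | step 8 | (14R)-16-{[tert-butyl(dimethyl)silyl]oxy}-15-[(1H-imidazol-1-ylcarbonothioyl)oxy]-14-(prop-2-yn-1-yloxy)hexadecyl acetate | C#CCO[C@H](CCCCCCCCCCCCCOC(C)=O)C(CO[Si](C)(C)C(C)(C)C)OC(=S)n1ccnc1
F4 | step 6 | (14R)-hexadec-15-ene-1,14-diol | C=C[C@H](O)CCCCCCCCCCCCCO
F5 | step 6 | (3R)-16-{[tert-butyl(dimethyl)silyl]oxy}hexadec-1-en-3-ol | C=C[C@H](O)CCCCCCCCCCCCCO[Si](C)(C)C(C)(C)C
F6 | step 6 | tert-butyl(dimethyl){[(14R)-14-(prop-2-yn-1-yloxy)hexadec-15-en-1-yl]oxy}silane | C#CCO[C@H](CCCCCCCCCCCCCO[Si](C)(C)C(C)(C)C)C=C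
F7 | step 6 | (14R)-14-(prop-2-yn-1-yloxy)hexadec-15-en-1-ol | C#CCO[C@H](CCCCCCCCCCCCCO)C=C
F8 | step 10 | 13-[(2R,3R)-3-({[tert-butyl(dimethyl)silyl]oxy}methyl)-5-hydroxy-4-methylideneoxolan-2-yl]tridecyl acetate, anomer mixture | C=C1C(O)O[C@H](CCCCCCCCCCCCCOC(C)=O)[C@H]1CO[Si](C)(C)C(C)(C)C
F0 | step 11 | none | none
F0 | step 4 | none | none
A1 | alternative 1 | (5R)-5-[13-(tert-butyldimethylsilyloxy)tridecyl]furan-2(5H)-one | O=C1O[C@H](CCCCCCCCCCCCCO[Si](C)(C)C(C)(C)C)C=C1
A2 | alternative 1 | (3R,4S,5R)-3-[(dimethylamino)methyl]-4-[tris(methylsulfanyl)methyl]-5-[13-(tert-butyldimethylsilyloxy)tridecyl]oxolan-2-one | CN(C)C[C@@H]1C(=O)O[C@H](CCCCCCCCCCCCCO[Si](C)(C)C(C)(C)C)[C@H]1C(SC)(SC)SC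
A3 | alternative 2 | (2R,3S)-5-oxo-2-(prop-2-en-1-yl)oxolane-3-carbaldehyde | C1C(=O)O[C@H](CC=C)[C@H]1C=O
A4 | alternative 3 | (14R,15R)-15-({[tert-butyl(dimethyl)silyl]oxy}methyl)-14-hydroxyheptadec-16-yn-1-yl acetate | O[C@H](CCCCCCCCCCCCCOC(C)=O)[C@H](C#C)CO[Si](C)(C)C(C)(C)C
A5 | alternative 3 | 13-[(2R,3R)-3-({[tert-butyl(dimethyl)silyl]oxy}methyl)-4-methylidene-5-oxooxolan-2-yl]tridecyl acetate | C=C1C(=O)O[C@H](CCCCCCCCCCCCCOC(C)=O)[C@H]1CO[Si](C)(C)C(C)(C)C
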